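**Retrosynthetic overview**
1. The central CH2–CH2 bond is cut last: a primary radical from the right-half acid (stored as a cis γ-lactone) adds, under visible light, to a left-half 2-methyl-1,3-diene; chromium-mediated γ-protonation fixes azulene C5 and the ring alkene.
2. Left half from (S)-limonene: cyclopentene by aldol, tertiary carbinol by epoxidation and SmI2 opening, seven-membered ring by metathesis, cis fusion by OH-directed hydrogenation, then cuprate/methylenation and triflate/methyl coupling to the diene.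
3. Right half from (R)-carvone plus an epoxy iodide from L-malic-derived (S)-α-hydroxy-γ-butyrolactone: α′-dialkylation (quaternary carbon), Criegee rearrangement (ring C–O), 7-endo epoxide opening (oxepane), then epoxidation / Wharton / Johnson–Claisen / lactonisation (last two ring centres).
4. Ring order: left cyclopentene, then cycloheptene; right cyclohexene (bought), then oxepane, then γ-lactone; fragment union is the final step.

Assumption: the target is made exactly as the SMILES is written, i.e. (1S,3aS,5R,8aS) in the azulene half and (3S,5aS,6S,7R,9aR) in the benzoxepine half, whose ether ring is therefore cis-fused (5a-CH3 and 9a-H on the same face).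

**Step 1**
Reactants: 1 (S)-(−)-limonene
Product: 2 (3S)-6-oxo-3-(prop-1-en-2-yl)heptanal
Conditions: O3 (1.0 equiv), CH2Cl2, −78 °C; then Me2S, −78 °C → rt
Reagents that add atoms: ozone, [O-][O+]=O
Why: Ozonolysis cleaves the more electron-rich trisubstituted ring alkene in preference to the isopropenyl group and leaves the stereocentre untouched.

**Step 2**
Reactants: 2 (3S)-6-oxo-3-(prop-1-en-2-yl)heptanal
Product: 3 (5R)-2-methyl-5-(prop-1-en-2-yl)cyclopent-1-ene-1-carbaldehyde
Conditions: piperidine (cat.), AcOH (cat.), toluene, reflux (Dean–Stark)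
Reagents that add atoms: none
Why: Amine-catalysed intramolecular aldol condensation (aldehyde enamine onto the methyl ketone, five-ring closure, dehydration).

**Step 3**
Reactants: 3 (5R)-2-methyl-5-(prop-1-en-2-yl)cyclopent-1-ene-1-carbaldehyde
Product: 4 (1R,2R,5S)-5-methyl-2-(prop-1-en-2-yl)-6-oxabicyclo[3.1.0]hexane-1-carbaldehyde
Conditions: 30% H2O2, NaOH (cat.), MeOH, 0 °C
Reagents that add atoms: hydrogen peroxide, OO
Why: Weitz–Scheffer nucleophilic epoxidation occurs on the face opposite the adjacent isopropenyl group and sets the tertiary C–O centre (later azulene C1).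

**Step 4**
Reactants: 4 epoxy aldehyde
Product: 5 (E)-N-methoxy-N-methyl-3-[(1R,2R,5S)-5-methyl-2-(prop-1-en-2-yl)-6-oxabicyclo[3.1.0]hexan-1-yl]prop-2-enamide
Conditions: Ph3P=CHC(O)N(OMe)Me, toluene, 80 °C
Reagents that add atoms: N-methoxy-N-methyl-2-(triphenylphosphoranylidene)acetamide, CON(C)C(=O)C=P(c1ccccc1)(c1ccccc1)c1ccccc1
Why: Wittig olefination with a stabilised ylide gives the E enamide.

**Step 5**
Reactants: 5 epoxy enamide
Product: 6 (E)-3-[(2S,5R)-2-hydroxy-2-methyl-5-(prop-1-en-2-yl)cyclopentylidene]-N-methoxy-N-methylpropanamide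
Conditions: SmI2 (2.5 equiv), THF/HMPA, MeOH (2 equiv), −78 °C
Reagents that add atoms: none
Why: Reductive vinyl-epoxide opening by SmI2 breaks the allylic C–O bond and α-protonation gives the β,γ-unsaturated amide; the tertiary carbinol keeps its configuration and allylic strain places the chain trans to the carbinol carbon (E).

**Step 6**
Reactants: 6 hydroxy amide
Product: 7 (E)-5-[(2S,5R)-2-hydroxy-2-methyl-5-(prop-1-en-2-yl)cyclopentylidene]pent-1-en-3-one
Conditions: CH2=CHMgBr (3.5 equiv), THF, −78 → 0 °C; cold aq. NH4Cl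
Reagents that add atoms: vinylmagnesium bromide, C=C[Mg]Br
Why: Weinreb ketone synthesis, in which the chelated tetrahedral intermediate prevents over-addition and the excess Grignard covers the free OH.

**Step 7**
Reactants: 7 vinyl ketone
Product: 8 (1S,3aR)-1-hydroxy-1,4-dimethyl-2,3,3a,7-tetrahydroazulen-6(1H)-one
Conditions: second-generation Grubbs catalyst (5 mol %), CH2Cl2, 40 °C
Reagents that add atoms: none
Why: Ring-closing metathesis of the vinyl ketone with the isopropenyl group closes the seven-membered ring as a β-methyl enone; the E exocyclic alkene holds the chain next to the isopropenyl group.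

**Step 8**
Reactants: 8 dienone
Product: 9 (1S,3aS,8aS)-1-hydroxy-1,4-dimethyl-2,3,3a,7,8,8a-hexahydroazulen-6(1H)-one
Conditions: [Ir(cod)(PCy3)(py)]PF6 (5 mol %), H2 (1 atm), CH2Cl2, rt
Reagents that add atoms: none
Why: Hydroxyl-directed hydrogenation delivers H2 to the C8=C8a alkene from the face of the tertiary OH, giving the cis ring fusion (8aS), while the hindered conjugated alkene is left.

**Step 9**
Reactants: 9 enone
Product: 13 (1S,3aS,8aS)-1-hydroxy-1,4,4-trimethyl-5-methylideneoctahydroazulen-6(1H)-one, via dilithium enolate 10 (not isolated), via Mannich base 11 (not isolated), via ammonium iodide 12 (not isolated)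
Conditions: Me2CuLi (2.5 equiv), Et2O, −40 → 0 °C; CH2=NMe2+ I−, THF, −78 °C → rt; aq. work-up; MeI, CH2Cl2; then aq. NaHCO3, rt
Reagents that add atoms: lithium dimethylcuprate, [Li+].C[Cu-]C; N,N-dimethylmethyleneiminium iodide, C=[N+](C)C.[I-]
Why: Cuprate 1,4-addition creates the gem-dimethyl carbon and a regiospecific enolate, which undergoes Mannich reaction and, after N-methylation, loses trimethylamine (Eschenmoser methylenation).

**Step 10**
Reactants: 13 α-methylene ketone
Product: 14 (1S,3aS,8aS)-1-hydroxy-1,4,4-trimethyl-5-methylidene-1,2,3,3a,4,5,8,8a-octahydroazulen-6-yl trifluoromethanesulfonate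
Conditions: KN(SiMe3)2 (2.2 equiv), THF, −78 °C; then PhNTf2 (1.1 equiv), −78 °C
Reagents that add atoms: N-phenylbis(trifluoromethanesulfonimide), O=S(=O)(N(c1ccccc1)S(=O)(=O)C(F)(F)F)C(F)(F)F
Why: Only C7 carries α-hydrogens, so kinetic deprotonation gives the cross-conjugated dienolate, which is O-sulfonylated (enol triflate formation); the hindered tertiary alkoxide is not expected to be triflated at −78 °C.

**Step 11**
Reactants: 14 dienyl triflate
Product: 15 (1S,3aS,8aS)-1,4,4,6-tetramethyl-5-methylidene-1,2,3,3a,4,5,8,8a-octahydroazulen-1-ol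
Conditions: MeMgBr (3 equiv), Fe(acac)3 (5 mol %), THF/NMP, −20 °C
Reagents that add atoms: methylmagnesium bromide, C[Mg]Br
Why: Iron-catalysed Kumada-type cross-coupling replaces the alkenyl triflate by methyl without moving the alkene.

**Step 12**
Reactants: 16 (S)-3-hydroxyoxolan-2-one
Product: 17 (R)-3-chlorooxolan-2-one
Conditions: PPh3, N-chlorosuccinimide, CH2Cl2, 0 °C → rt
Reagents that add atoms: N-chlorosuccinimide, O=C1CCC(=O)N1Cl
Why: Appel-type chlorination displaces the oxyphosphonium by SN2 and so inverts the carbinol centre.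

**Step 13**
Reactants: 17 (R)-3-chlorooxolan-2-one
Product: 19 2-[(2S)-3,3-dimethyloxiran-2-yl]ethan-1-ol, via chlorohydrin 18 (not isolated)
Conditions: MeMgBr (2.2 equiv), THF, −78 → 0 °C; then 2 M NaOH, rt
Reagents that add atoms: methylmagnesium bromide, C[Mg]Br
Why: Double Grignard addition to the lactone gives the tertiary alkoxide, which closes to the epoxide by intramolecular SN2 (second inversion), so the epoxide carbon is (S).

**Step 14**
Reactants: 19 epoxy alcohol
Product: 20 (2S)-2-(2-iodoethyl)-3,3-dimethyloxirane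
Conditions: I2, PPh3, imidazole, CH2Cl2, 0 °C
Reagents that add atoms: iodine, II
Why: Appel iodination of the primary alcohol under imidazole buffering leaves the epoxide and its stereocentre intact.

**Step 15**
Reactants: 21 (R)-(−)-carvone; 20 epoxy iodide
Product: 22 (5R)-6-{2-[(2S)-3,3-dimethyloxiran-2-yl]ethyl}-2-methyl-5-(prop-1-en-2-yl)cyclohex-2-en-1-one (C6 epimers)
Conditions: LiN(iPr)2 (1.05 equiv), THF, −78 °C; then 20, DMPU, −78 → −20 °C
Reagents that add atoms: none
Why: The kinetic α′-enolate of carvone is alkylated by the primary iodide (SN2); the new centre is re-enolised in step 16, so its configuration does not matter.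

**Step 16**
Reactants: 22 alkylated carvone
Product: 23 (5S,6R)-6-{2-[(2S)-3,3-dimethyloxiran-2-yl]ethyl}-2,6-dimethyl-5-(prop-1-en-2-yl)cyclohex-2-en-1-one
Conditions: LiN(iPr)2 (1.1 equiv), THF, −78 °C; MeI, −78 → 0 °C
Reagents that add atoms: iodomethane, CI
Why: Diastereoselective enolate alkylation: MeI approaches anti to the adjacent isopropenyl group, so the quaternary carbon carries methyl trans and the epoxy chain cis to isopropenyl.

**Step 17**
Reactants: 23 dialkylated carvone
Product: 25 (1R,6R)-6-{2-[(2S)-3,3-dimethyloxiran-2-yl]ethyl}-4,6-dimethyl-5-oxocyclohex-3-en-1-yl acetate, via methoxy hydroperoxide 24 (not isolated)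
Conditions: O3, CH2Cl2/MeOH, −78 °C; then Ac2O, Et3N, DMAP (cat.), 0 → 40 °C
Reagents that add atoms: ozone, [O-][O+]=O; methanol, CO
Why: Ozonolysis of the isopropenyl group in methanol and Criegee rearrangement of the derived peracetate replace C–C by C–O with retention at the migrating ring carbon; the acetyl carbons are the former isopropenyl C(CH3).

**Step 18**
Reactants: 25 acetate
Product: 27 (3S,5aR,9aR)-3-hydroxy-2,2,5a,7-tetramethyl-3,4,5,5a,9,9a-hexahydro-1-benzoxepin-6(2H)-one, via hydroxy epoxide 26 (not isolated)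
Conditions: K2CO3 (cat.), MeOH, 0 °C; then BF3·OEt2 (20 mol %), CH2Cl2, −78 → −40 °C
Reagents that add atoms: none
Why: Methanolysis frees the ring alcohol (cis to the epoxy chain) and BF3 activation opens the epoxide at its tertiary carbon (SN1-like 7-endo oxacyclisation), giving the cis-fused oxepane with the (3S) carbinol untouched.

**Step 19**
Reactants: 27 oxepane enone
Product: 28 7,8-epoxide of 27 with the oxirane on the face of the 5a-methyl group
Conditions: 30% H2O2, NaOH, MeOH, 0 °C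
Reagents that add atoms: hydrogen peroxide, OO
Why: Weitz–Scheffer epoxidation: hydroperoxide adds axially to C8 anti to the C9a–O bond, as in carvone, so the epoxide lies on the face of the 5a-methyl group.

**Step 20**
Reactants: 28 epoxy ketone
Product: 29 (3S,5aS,8R,9aR)-2,2,5a,7-tetramethyl-2,3,4,5,5a,8,9,9a-octahydro-1-benzoxepine-3,8-diol
Conditions: N2H4·H2O (3 equiv), AcOH (cat.), MeOH, 0 °C → rt
Reagents that add atoms: none
Why: Wharton transposition: the epoxy hydrazone loses N2 to give the allylic alcohol with the C8–O bond and its configuration retained and the alkene moved to C6=C7.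

**Step 21**
Reactants: 29 allylic alcohol
Product: 30 ethyl 2-[(3S,5aS,6R,9aR)-3-hydroxy-2,2,5a,7-tetramethyl-2,3,4,5,5a,6,9,9a-octahydro-1-benzoxepin-6-yl]acetate
Conditions: MeC(OEt)3 (10 equiv), EtCO2H (cat.), xylene, 140 °C (EtOH distilled off); mild acidic work-up
Reagents that add atoms: triethyl orthoacetate, CCOC(C)(OCC)OCC
Why: Johnson–Claisen rearrangement: the suprafacial [3,3] shift forms the C6–CH2 bond on the face of the C8 oxygen (cis to the 5a-methyl) and moves the alkene to C7=C8; the hindered C3–OH is only reversibly exchanged.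

**Step 22**
Reactants: 30 ester
Product: 32 γ-lactone of [(3S,5aS,6S,7R,9aR)-3,7-dihydroxy-2,2,5a,7-tetramethyldecahydro-1-benzoxepin-6-yl]acetic acid, via unsaturated acid 31 (not isolated)
Conditions: LiOH, THF/H2O, rt; HCl to pH 3; then Amberlyst-15, CH2Cl2, rt
Reagents that add atoms: lithium hydroxide, [Li+].[OH-]
Why: Saponification then acid-catalysed Markovnikov lactonisation: the tertiary C7 cation is captured by the tethered carboxyl, which can only give the cis-fused γ-lactone and so sets C7 (O cis to the C6 side chain).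

**Step 23**
Reactants: 32 lactone; 15 diene
Product: 34 target, (3S,5aS,6S,7R,9aR)-6-{2-[(1S,3aS,5R,8aS)-1-hydroxy-1,4,4,6-tetramethyl-1,2,3,3a,4,5,8,8a-octahydroazulen-5-yl]ethyl}-2,2,5a,7-tetramethyldecahydro-1-benzoxepine-3,7-diol, via cesium carboxylate 33 (not isolated)
Conditions: CsOH·H2O (1.0 equiv), THF/H2O, rt, evaporate; then 15 (1.2 equiv), 4CzIPN (3 mol %), CrCl3 (10 mol %), 4,4′-di-tert-butyl-2,2′-bipyridine (12 mol %), H2O (10 equiv), DMA, 450 nm LEDs, rt
Reagents that add atoms: none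
Why: Proposed new method: photoexcited 4CzIPN oxidises carboxylate 33, which loses CO2 to a primary radical that adds to the unhindered exocyclic CH2 of diene 15; divalent chromium (from CrCl3 and the reduced photocatalyst) traps the allyl radical at its less hindered ring CH terminus on the convex face, and the allylchromium is protonated by chromium-bound water through a six-membered SE2′ transition state at the γ-carbon, which should put H on the convex face of azulene C5 (5R) and leave the C6=C7 alkene; the closest known reaction type is the dual photoredox/chromium three-component alkyl-allylation of aldehydes with 1,3-dienes (a proton here replaces the aldehyde), together with decarboxylative Giese addition.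

**Compound list**
1 | (S)-(−)-limonene | CC1=CC[C@H](CC1)C(C)=C | starting material
2 | (3S)-6-oxo-3-(prop-1-en-2-yl)heptanal | O=CC[C@H](CCC(C)=O)C(C)=C | intermediate
3 | (5R)-2-methyl-5-(prop-1-en-2-yl)cyclopent-1-ene-1-carbaldehyde | O=CC1=C(C)CC[C@@H]1C(C)=C | intermediate
4 | (1R,2R,5S)-5-methyl-2-(prop-1-en-2-yl)-6-oxabicyclo[3.1.0]hexane-1-carbaldehyde (epoxide trans to isopropenyl) | O=C[C@]12O[C@@]1(C)CC[C@@H]2C(C)=C | intermediate
5 | (E)-N-methoxy-N-methyl-3-[(1R,2R,5S)-5-methyl-2-(prop-1-en-2-yl)-6-oxabicyclo[3.1.0]hexan-1-yl]prop-2-enamide | CON(C)C(=O)/C=C/[C@]12O[C@@]1(C)CC[C@@H]2C(C)=C | intermediate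
6 | (E)-3-[(2S,5R)-2-hydroxy-2-methyl-5-(prop-1-en-2-yl)cyclopentylidene]-N-methoxy-N-methylpropanamide | CON(C)C(=O)C/C=C1/[C@@](C)(O)CC[C@@H]1C(C)=C | intermediate
7 | (E)-5-[(2S,5R)-2-hydroxy-2-methyl-5-(prop-1-en-2-yl)cyclopentylidene]pent-1-en-3-one | C=CC(=O)C/C=C1/[C@@](C)(O)CC[C@@H]1C(C)=C | intermediate
8 | (1S,3aR)-1-hydroxy-1,4-dimethyl-2,3,3a,7-tetrahydroazulen-6(1H)-one | O=C1C=C(C)[C@H]2CC[C@](C)(O)C2=CC1 | intermediate
9 | (1S,3aS,8aS)-1-hydroxy-1,4-dimethyl-2,3,3a,7,8,8a-hexahydroazulen-6(1H)-one (cis-fused) | O=C1C=C(C)[C@H]2CC[C@](C)(O)[C@H]2CC1 | intermediate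
10 | dilithium enolate/alkoxide of (1S,3aS,8aS)-1-hydroxy-1,4,4-trimethyloctahydroazulen-6(1H)-one | [Li+].[Li+].[O-]C1=CC(C)(C)[C@H]2CC[C@](C)([O-])[C@H]2CC1 | intermediate
11 | (1S,3aS,8aS)-5-[(dimethylamino)methyl]-1-hydroxy-1,4,4-trimethyloctahydroazulen-6(1H)-one (C5 epimers) | CN(C)CC1C(=O)CC[C@H]2[C@H](CC[C@]2(C)O)C1(C)C | intermediate
12 | N-methyl ammonium iodide of 11 | C[N+](C)(C)CC1C(=O)CC[C@H]2[C@H](CC[C@]2(C)O)C1(C)C.[I-] | intermediate
13 | (1S,3aS,8aS)-1-hydroxy-1,4,4-trimethyl-5-methylideneoctahydroazulen-6(1H)-one | C=C1C(=O)CC[C@H]2[C@H](CC[C@]2(C)O)C1(C)C | intermediate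
14 | (1S,3aS,8aS)-1-hydroxy-1,4,4-trimethyl-5-methylidene-1,2,3,3a,4,5,8,8a-octahydroazulen-6-yl trifluoromethanesulfonate | C=C1C(OS(=O)(=O)C(F)(F)F)=CC[C@H]2[C@H](CC[C@]2(C)O)C1(C)C | intermediate
15 | (1S,3aS,8aS)-1,4,4,6-tetramethyl-5-methylidene-1,2,3,3a,4,5,8,8a-octahydroazulen-1-ol | C=C1C(C)=CC[C@H]2[C@H](CC[C@]2(C)O)C1(C)C | intermediate
16 | (S)-3-hydroxyoxolan-2-one [(S)-α-hydroxy-γ-butyrolactone] | O[C@H]1CCOC1=O | starting material
17 | (R)-3-chlorooxolan-2-one | Cl[C@@H]1CCOC1=O | intermediate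
18 | (R)-3-chloro-4-methylpentane-1,4-diol (formed as its alkoxide) | OCC[C@@H](Cl)C(C)(C)O | intermediate
19 | 2-[(2S)-3,3-dimethyloxiran-2-yl]ethan-1-ol | OCC[C@@H]1OC1(C)C | intermediate
20 | (2S)-2-(2-iodoethyl)-3,3-dimethyloxirane | ICC[C@@H]1OC1(C)C | intermediate
21 | (R)-(−)-carvone | CC1=CC[C@H](CC1=O)C(C)=C | starting material
22 | (5R)-6-{2-[(2S)-3,3-dimethyloxiran-2-yl]ethyl}-2-methyl-5-(prop-1-en-2-yl)cyclohex-2-en-1-one (C6 epimers) | CC1=CC[C@@H](C(C)=C)C(CC[C@@H]2OC2(C)C)C1=O | intermediate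
23 | (5S,6R)-6-{2-[(2S)-3,3-dimethyloxiran-2-yl]ethyl}-2,6-dimethyl-5-(prop-1-en-2-yl)cyclohex-2-en-1-one (6-CH3 trans to isopropenyl) | CC1=CC[C@@H](C(C)=C)[C@@](C)(CC[C@@H]2OC2(C)C)C1=O | intermediate
24 | (6R)-6-{2-[(2S)-3,3-dimethyloxiran-2-yl]ethyl}-5-(1-hydroperoxy-1-methoxyethyl)-2,6-dimethylcyclohex-2-en-1-one (ring centres as in 23) | CC1=CC[C@@H](C(C)(OC)OO)[C@@](C)(CC[C@@H]2OC2(C)C)C1=O | intermediate
25 | (1R,6R)-6-{2-[(2S)-3,3-dimethyloxiran-2-yl]ethyl}-4,6-dimethyl-5-oxocyclohex-3-en-1-yl acetate | CC1=CC[C@@H](OC(C)=O)[C@@](C)(CC[C@@H]2OC2(C)C)C1=O | intermediate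
26 | (5R,6R)-6-{2-[(2S)-3,3-dimethyloxiran-2-yl]ethyl}-5-hydroxy-2,6-dimethylcyclohex-2-en-1-one | CC1=CC[C@@H](O)[C@@](C)(CC[C@@H]2OC2(C)C)C1=O | intermediate
27 | (3S,5aR,9aR)-3-hydroxy-2,2,5a,7-tetramethyl-3,4,5,5a,9,9a-hexahydro-1-benzoxepin-6(2H)-one (cis-fused) | CC1=CC[C@H]2OC(C)(C)[C@@H](O)CC[C@@]2(C)C1=O | intermediate
28 | 7,8-epoxide of 27, oxirane on the face of the 5a-methyl group | C[C@@]12O[C@@H]1C[C@H]3OC(C)(C)[C@@H](O)CC[C@@]3(C)C2=O | intermediate
29 | (3S,5aS,8R,9aR)-2,2,5a,7-tetramethyl-2,3,4,5,5a,8,9,9a-octahydro-1-benzoxepine-3,8-diol | CC1=C[C@]2(C)CC[C@H](O)C(C)(C)O[C@@H]2C[C@H]1O | intermediate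
30 | ethyl 2-[(3S,5aS,6R,9aR)-3-hydroxy-2,2,5a,7-tetramethyl-2,3,4,5,5a,6,9,9a-octahydro-1-benzoxepin-6-yl]acetate | CCOC(=O)C[C@@H]1C(C)=CC[C@H]2OC(C)(C)[C@@H](O)CC[C@@]12C | intermediate
31 | 2-[(3S,5aS,6R,9aR)-3-hydroxy-2,2,5a,7-tetramethyl-2,3,4,5,5a,6,9,9a-octahydro-1-benzoxepin-6-yl]acetic acid | OC(=O)C[C@@H]1C(C)=CC[C@H]2OC(C)(C)[C@@H](O)CC[C@@]12C | intermediate
32 | cis-fused γ-lactone of [(3S,5aS,6S,7R,9aR)-3,7-dihydroxy-2,2,5a,7-tetramethyldecahydro-1-benzoxepin-6-yl]acetic acid | O=C1C[C@H]2[C@]3(C)CC[C@H](O)C(C)(C)O[C@@H]3CC[C@@]2(C)O1 | intermediate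
33 | cesium [(3S,5aS,6S,7R,9aR)-3,7-dihydroxy-2,2,5a,7-tetramethyldecahydro-1-benzoxepin-6-yl]acetate | [Cs+].[O-]C(=O)C[C@H]1[C@]2(C)CC[C@H](O)C(C)(C)O[C@@H]2CC[C@@]1(C)O | intermediate
34 | (3S,5aS,6S,7R,9aR)-6-{2-[(1S,3aS,5R,8aS)-1-hydroxy-1,4,4,6-tetramethyl-1,2,3,3a,4,5,8,8a-octahydroazulen-5-yl]ethyl}-2,2,5a,7-tetramethyldecahydro-1-benzoxepine-3,7-diol | CC1=CC[C@H]2[C@H](CC[C@]2(C)O)C(C)(C)[C@@H]1CC[C@H]1[C@]2(C)CC[C@H](O)C(C)(C)O[C@@H]2CC[C@@]1(C)O | target

**Step count and risks**
Total: 23 steps. Longest linear sequence: 12 steps (steps 1–11 then 23, or steps 12–22 then 23).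

Steps most likely to fail:

Step 10 (kinetic enol triflation of α-methylene ketone 13; Michael self-addition of the dienolate or triflation of the alkoxide may compete). Fallback: set out from 9 and run the cuprate/CH2=NMe2+ I− sequence of step 9 but stop at and isolate Mannich base 11, so the enone is masked during enolisation. KN(SiMe3)2/PhNTf2 gives the amino enol triflate F1, MeMgBr/Fe(acac)3 gives the allylic amine F2, MeI gives the ammonium iodide F3, and KOtBu (Hofmann elimination; the only β-hydrogen is on the ring carbon) comes back at diene 15.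

Step 18 (BF3-mediated 7-endo epoxide opening; 6-exo closure to a tetrahydropyran or Meinwald rearrangement may dominate). Fallback: set out from acetate 25 and isomerise the epoxide with Et3SiOTf/DBU to the allylic silyl ether F4 (the C–O bond of the future C3 is not touched). K2CO3/MeOH removes the acetate to give alcohol F5. Cobalt-hydride Markovnikov hydroalkoxylation of the new isopropenyl group (achiral Co(salen), divalent cobalt, N-fluoro-2,4,6-trimethylpyridinium tetrafluoroborate, PhSiH3) can only place the ring oxygen on the tertiary carbon and gives the silylated oxepane F6. Bu4NF then comes back at 27.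

Step 23 (the proposed new union; capture of the allyl radical by chromium and the face and site of protonation are untested). Fallback with known chemistry: set out from α-methylene ketone 13 and lactone 32 (opened to carboxylate 33 as in step 23). A decarboxylative Giese addition (Ir[dF(CF3)ppy]2(dtbbpy)PF6, DMF, blue LEDs) gives ketone F7, with the enolate protonated on the convex face. 2,4,6-Triisopropylbenzenesulfonyl hydrazide converts it to the hydrazone F8, and a Shapiro reaction (n-BuLi in excess, deprotonation at the CH2 side, then MeI) installs the methyl-bearing alkene and comes back at target 34.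

**Further compounds**
F1 | step 10 | (1S,3aS,8aS)-5-[(dimethylamino)methyl]-1-hydroxy-1,4,4-trimethyl-1,2,3,3a,4,5,8,8a-octahydroazulen-6-yl trifluoromethanesulfonate | CN(C)CC1C(OS(=O)(=O)C(F)(F)F)=CC[C@H]2[C@H](CC[C@]2(C)O)C1(C)C
F2 | step 10 | (1S,3aS,8aS)-5-[(dimethylamino)methyl]-1,4,4,6-tetramethyl-1,2,3,3a,4,5,8,8a-octahydroazulen-1-ol | CN(C)CC1C(C)=CC[C@H]2[C@H](CC[C@]2(C)O)C1(C)C
F3 | step 10 | N-methyl ammonium iodide of F2 | C[N+](C)(C)CC1C(C)=CC[C@H]2[C@H](CC[C@]2(C)O)C1(C)C.[I-]
F4 | step 18 | (1R,6R)-4,6-dimethyl-6-[(3S)-4-methyl-3-(triethylsilyloxy)pent-4-en-1-yl]-5-oxocyclohex-3-en-1-yl acetate | CC1=CC[C@@H](OC(C)=O)[C@@](C)(CC[C@H](O[Si](CC)(CC)CC)C(C)=C)C1=O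
F5 | step 18 | (5R,6R)-5-hydroxy-2,6-dimethyl-6-[(3S)-4-methyl-3-(triethylsilyloxy)pent-4-en-1-yl]cyclohex-2-en-1-one | CC1=CC[C@@H](O)[C@@](C)(CC[C@H](O[Si](CC)(CC)CC)C(C)=C)C1=O
F6 | step 18 | 3-O-triethylsilyl ether of 27 | CC1=CC[C@H]2OC(C)(C)[C@@H](O[Si](CC)(CC)CC)CC[C@@]2(C)C1=O
F7 | step 23 | 6-oxo analogue of the target lacking the 6-methyl group and the C6=C7 alkene (ketone at azulene C6, side chain at C5 as in 34) | O=C1CC[C@H]2[C@H](CC[C@]2(C)O)C(C)(C)[C@@H]1CC[C@H]1[C@]2(C)CC[C@H](O)C(C)(C)O[C@@H]2CC[C@@]1(C)O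
F8 | step 23 | 2,4,6-triisopropylbenzenesulfonyl hydrazone of F7 | CC(C)c1cc(C(C)C)c(S(=O)(=O)NN=C2CC[C@H]3[C@H](CC[C@]3(C)O)C(C)(C)[C@@H]2CC[C@H]2[C@]3(C)CC[C@H](O)C(C)(C)O[C@@H]3CC[C@@]2(C)O)c(C(C)C)c1
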